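A neighbour flask charged with 0.25 M of substrate stands beside ours at 0.10 M, so we want a rule that carries from one charge to the other.

substrate 0.10 M; time 5.0 d

    substrate → ring (k1 = 0.0057 min⁻¹)
    2 substrate → open dimer (k2 = 0.63 M⁻¹ min⁻¹)
    ring ⇌ isomer of the product (K3 = 0.23, k3 = 0.0022 min⁻¹)
    substrate + ring ⇌ idle adduct, settled at all times (K4 = 5.5 M⁻¹)

- in percentages every species weighs as the substrate in it: one open dimer or idle adduct counts as two
- for ring the idle adduct is counted in
- where a step has two of a species, its rate is k times that concentration squared, and two are used at each turn
- in an amount of ring, one idle adduct counts as one ring
- the reaction counts as stopped when no species that holds the substrate changes by six tenths of a point or more over the second half of the time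
- run time (flask): 5.0 d

- at 5.0 d, what has stopped the reaction, if anything has (all of the substrate has reacted / forward and back rates have come level / it is still moving)
- the ring standing at 5.0 d, as a percentage of the substrate charged

We begin by turning the constants into times at the charge. The ring step has the time constant 175 min and the dimer step 7.94 min. The run holds 41.0 time constants of the ring step, so our answer to the first question is: all of the substrate has reacted.

The dimer step draws with the square of the substrate and the ring step with its first power, so their ratio falls as the substrate falls. The ratio of the two times, 0.0452, is the fraction of the charge left at which both steps draw equally: the crossover fraction, the inverse of the selectivity factor at the charge. Leaving the idle adduct aside and calling this fraction x, substrate reacting at fraction s of the charge goes to ring with the share x/(x+s). Summed from the whole charge down to nothing, this gives a pool of ring and isomer equal to x times the natural logarithm of one plus 1/x, or 14.2% of the charge. The forward half-life of ring, 0.22 d, is short against the run, so we let ring and isomer balance, and ring keeps 11.5%.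

The weak link is the idle adduct, which withholds substrate from both steps in proportion to K4 times the ring standing. That pool of ring and isomer rises from nothing to the figure above, so as a rough estimate we take the load at its mean, 0.0391. The dimer step feels this load twice and the ring step once, which raises the crossover fraction to 0.0470. The same rule then gives the ring we commit to: 11.9%.

The forecast says all of the substrate has reacted and ring 11.7%, on the ground that “Ring and dimer compete for substrate”. Our figure differs from it by 0.16 percentage points.

The flask gives all of the substrate has reacted, with 0% of the substrate left and ring at 11.8% at 5.0 d. Just after the start the dimer step uses substrate 20 times as fast as the ring step, and its turnover reaches its midpoint by 0.104 h against 0.581 h for the ring step; at 5.00 d open dimer stands at 85.5%. In the neighbour flask the crossover fraction drops to 0.0181, so the rule without the adduct's correction gives 5.93% ring, and that flask stands at 6.08%.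

The constants are invented.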